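## Retrosynthetic overview

1. Target ⇒ 4,5-dihydro form of a cross-conjugated 3a-allyl cyclohexadienone; the last step is a chemoselective CuH 1,4-reduction of the α-methoxy-enone arm, with C5 fixed by equilibration.
2. Dienone ⇒ key disconnection C3–C3a: a dearomatising ipso-Friedel–Crafts closure of a β-aryloxy benzylic cation onto the allyl-bearing carbon of a tetra-oxygenated benzene, the para-OMe leaving as MeOH. This one step breaks the aromaticity, closes the dihydrofuran ring and sets C3 and the quaternary C3a from C2.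
3. Cyclisation substrate (8-O-4′-type carbinol) ⇒ C2–C3 bond from 3,4,5-trimethoxyphenyl Grignard and an (R)-2-aryloxypropanoate (one-pot DIBAL/ArMgBr).
4. (R)-Aryloxypropanoate ⇒ Mitsunobu inversion of ethyl (S)-lactate (the only purchased stereocentre, becomes C2) with 6-allyl-2,3,4-trimethoxyphenol ⇒ Claisen ⇒ 2,3,4-trimethoxyphenol + allyl bromide.
5. Ring order: the benzene ring is bought; the O-heterocycle forms in the dearomatising step; the carbocycle is then taken from dienone to enone.

Assumption: 2,3,4-trimethoxyphenol and 3,4,5-trimethoxyphenylmagnesium bromide (0.5 M in THF) are bought as catalogue items.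

The target is read as (2R,3S,3aS,5S): 2-Me/3-Ar trans, 3-Ar/3a-allyl cis, 5-OMe trans to 3a-allyl.

## Route

Step 1
Reactants: 1 2,3,4-trimethoxyphenol; 2 allyl bromide
Product: 3 1-(allyloxy)-2,3,4-trimethoxybenzene
Conditions: K2CO3, acetone, reflux
Reagents that add atoms: none
Why: Williamson ether synthesis (phenoxide SN2 on allyl bromide); no stereocentre is involved.

Step 2
Reactants: 3 1-(allyloxy)-2,3,4-trimethoxybenzene
Product: 4 6-allyl-2,3,4-trimethoxyphenol
Conditions: PhNEt2, 200 °C, sealed tube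
Reagents that add atoms: none
Why: Aromatic Claisen rearrangement ([3,3]) delivers allyl to the only free ortho carbon and tautomerises back to the phenol, because the other ortho carbon and the para carbon carry OMe and a shift there can only revert.

Step 3
Reactants: 4 6-allyl-2,3,4-trimethoxyphenol; 5 ethyl (S)-lactate
Product: 6 ethyl (2R)-2-(6-allyl-2,3,4-trimethoxyphenoxy)propanoate
Conditions: PPh3, DIAD, THF, 0 °C → rt
Reagents that add atoms: none
Why: Mitsunobu etherification of the activated secondary lactate hydroxyl proceeds by SN2 with clean inversion, turning the (S)-lactate into the (R)-aryl ether centre that becomes C2 of the target.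

Step 4
Reactants: 6 ethyl (2R)-2-(6-allyl-2,3,4-trimethoxyphenoxy)propanoate; 7 3,4,5-trimethoxyphenylmagnesium bromide
Product: 9 (2R)-2-(6-allyl-2,3,4-trimethoxyphenoxy)-1-(3,4,5-trimethoxyphenyl)propan-1-ol (both C1 epimers), via aldehyde 8 (not isolated)
Conditions: DIBAL-H (1.05 equiv), CH2Cl2, −78 °C; then 7 (2.5 equiv), THF, −78 → 0 °C; Rochelle salt work-up
Reagents that add atoms: none
Why: One-pot partial ester reduction/Grignard addition stops at the aldehyde oxidation level at −78 °C and traps 8 in the same flask, so the epimerisable α-aryloxy aldehyde is never handled and C2 is retained; the new carbinol centre needs no control because it is ionised in step 5.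

Step 5
Reactants: 9 (2R)-2-(6-allyl-2,3,4-trimethoxyphenoxy)-1-(3,4,5-trimethoxyphenyl)propan-1-ol
Product: 12 (2R,3S,3aR)-3a-allyl-5,7-dimethoxy-2-methyl-3-(3,4,5-trimethoxyphenyl)-3,3a-dihydro-1-benzofuran-6(2H)-one, via benzylic cation 10 (not isolated), via cyclised oxocarbenium ion 11 (not isolated)
Conditions: TsOH·H2O (10 mol%), H2O (2 equiv), HFIP (0.01 M), 0 °C, 30 min; NaHCO3 quench
Reagents that add atoms: water, O
Why: Proposed new method: TsOH in HFIP ionises either carbinol epimer to the 3,4,5-trimethoxybenzyl cation 10, whose A(1,3)-minimised conformer (C2–H in the cation plane) is attacked from the ether-oxygen face by the allyl-bearing ring carbon (ortho to the ether O and para to the 3-OMe; attack at the OMe-bearing ortho carbon is more hindered and reversible), an ipso-Friedel–Crafts step that breaks aromaticity and sets C3 trans to the C2 methyl, while the aryl group takes the exo, pseudo-equatorial site of the forming envelope and so ends cis to the angular allyl at C3a; the O-methyl oxocarbenium ion 11 cannot re-aromatise and is hydrolysed by water with loss of MeOH to the vinylogous ester; the closest known reaction types are the acid-catalysed trans-dihydrobenzofuran closure of β-aryloxy benzylic cations and the demethylative ipso-cyclisation of p-methoxyarenes to cyclohexadienones.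

Step 6
Reactants: 12 (2R,3S,3aR)-3a-allyl-5,7-dimethoxy-2-methyl-3-(3,4,5-trimethoxyphenyl)-3,3a-dihydro-1-benzofuran-6(2H)-one
Product: 15 (2R,3S,3aS,5S)-3a-allyl-5,7-dimethoxy-2-methyl-3-(3,4,5-trimethoxyphenyl)-3,3a,4,5-tetrahydro-1-benzofuran-6(2H)-one (CNP0136253.1), via copper enolate 13 (not isolated), via C5 epimer 14 (not isolated)
Conditions: [(Ph3P)CuH]6 (0.4 equiv), H2O (5 equiv), PhH–THF, rt; then K2CO3 (cat.), MeOH, rt
Reagents that add atoms: none
Why: Stryker-type CuH conjugate reduction delivers hydride to C4 of the α-methoxy-enone arm (β-H, not donor-deactivated) and leaves the β-alkoxy vinylogous-ester arm and the terminal alkene alone, protonation of copper enolate 13 gives 15 together with its C5 epimer 14, and K2CO3/MeOH equilibrates the α-methoxy ketone to 15, in which 5-OMe is equatorial and trans to the pseudo-axial 3a-allyl (no 1,3-diaxial contact).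

## Compound list

1 | 2,3,4-trimethoxyphenol | COc1ccc(O)c(OC)c1OC | starting material
2 | allyl bromide | C=CCBr | starting material
3 | 1-(allyloxy)-2,3,4-trimethoxybenzene | C=CCOc1ccc(OC)c(OC)c1OC | intermediate
4 | 6-allyl-2,3,4-trimethoxyphenol | C=CCc1cc(OC)c(OC)c(OC)c1O | intermediate
5 | ethyl (S)-lactate | CCOC(=O)[C@H](C)O | starting material
6 | ethyl (2R)-2-(6-allyl-2,3,4-trimethoxyphenoxy)propanoate | CCOC(=O)[C@@H](C)Oc1c(CC=C)cc(OC)c(OC)c1OC | intermediate
7 | 3,4,5-trimethoxyphenylmagnesium bromide | COc1cc([Mg]Br)cc(OC)c1OC | starting material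
8 | (2R)-2-(6-allyl-2,3,4-trimethoxyphenoxy)propanal | O=C[C@@H](C)Oc1c(CC=C)cc(OC)c(OC)c1OC | intermediate
9 | (2R)-2-(6-allyl-2,3,4-trimethoxyphenoxy)-1-(3,4,5-trimethoxyphenyl)propan-1-ol, C1 epimer mixture | C[C@@H](Oc1c(CC=C)cc(OC)c(OC)c1OC)C(O)c1cc(OC)c(OC)c(OC)c1 | intermediate
10 | (2R)-2-(6-allyl-2,3,4-trimethoxyphenoxy)-1-(3,4,5-trimethoxyphenyl)propan-1-ylium (benzylic cation) | C[C@@H](Oc1c(CC=C)cc(OC)c(OC)c1OC)[CH+]c1cc(OC)c(OC)c(OC)c1 | intermediate
11 | cyclised 6-O-methyl oxocarbenium ion of dienone 12 (same C2, C3, C3a configuration as 12) | C=CC[C@@]12C=C(OC)C(=[O+]C)C(OC)=C1O[C@H](C)[C@H]2c1cc(OC)c(OC)c(OC)c1 | intermediate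
12 | (2R,3S,3aR)-3a-allyl-5,7-dimethoxy-2-methyl-3-(3,4,5-trimethoxyphenyl)-3,3a-dihydro-1-benzofuran-6(2H)-one (2-Me/3-Ar trans, 3-Ar/3a-allyl cis) | C=CC[C@@]12C=C(OC)C(=O)C(OC)=C1O[C@H](C)[C@H]2c1cc(OC)c(OC)c(OC)c1 | intermediate
13 | copper(I) enolate of 15 (C5=C6–OCu, phosphine ligands omitted) | C=CC[C@@]12CC(OC)=C(O[Cu])C(OC)=C1O[C@H](C)[C@H]2c1cc(OC)c(OC)c(OC)c1 | intermediate
14 | (2R,3S,3aS,5R)-3a-allyl-5,7-dimethoxy-2-methyl-3-(3,4,5-trimethoxyphenyl)-3,3a,4,5-tetrahydro-1-benzofuran-6(2H)-one (C5 epimer of 15) | C=CC[C@@]12C[C@@H](OC)C(=O)C(OC)=C1O[C@H](C)[C@H]2c1cc(OC)c(OC)c(OC)c1 | intermediate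
15 | CNP0136253.1, (2R,3S,3aS,5S)-3a-allyl-5,7-dimethoxy-2-methyl-3-(3,4,5-trimethoxyphenyl)-3,3a,4,5-tetrahydro-1-benzofuran-6(2H)-one | C=CC[C@@]12C[C@H](OC)C(=O)C(OC)=C1O[C@H](C)[C@H]2c1cc(OC)c(OC)c(OC)c1 | target

## Step count and risks

Total steps: 6. Longest linear sequence: 6 (1 → 3 → 4 → 6 → 9 → 12 → 15).

**Most likely to fail, in order:**

Step 5 (dearomatising ipso-Friedel–Crafts). The risks are:
- E1 loss of the C2 proton to an enol ether, followed by β-O-4-type cleavage;
- participation of the ortho-OMe oxygen, giving a benzodioxane;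
- acid-driven re-opening or dienone–phenol shift of 12;
- formation of the C3a epimer (aryl trans to allyl) if the endo, π-stacked transition state or acid equilibration wins. This is the least certain prediction in the route.

The fallback sets out from phenol 4 and Grignard 7 and returns at dienone 12. Copper-catalysed opening of (S)-propylene oxide by 7 (CuI cat., THF, −30 °C) gives (S)-1-(3,4,5-trimethoxyphenyl)propan-2-ol F1. Mitsunobu coupling of F1 with 4 (PPh3, DIAD, inversion) gives the deoxy ether 1-allyl-3,4,5-trimethoxy-2-{[(2R)-1-(3,4,5-trimethoxyphenyl)propan-2-yl]oxy}benzene F2. DDQ in wet CH2Cl2 at 0 °C then abstracts the benzylic hydride of F2, generating cation 10 without Brønsted acid. The ring closure is therefore kinetic, and 12 is not re-ionised after water hydrolyses 11.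

Step 6 (regio- and chemoselective 1,4-reduction, C5 configuration). The risks are 1,2-reduction, attack on the wrong enone arm, or a sluggish reaction next to the quaternary centre. The fallback sets out from 12 and returns at 15. Benzeneselenol (from PhSeSePh/NaBH4, EtOH, AcOH) adds reversibly in a 1,4 sense to the less hindered α-methoxy-enone arm. This gives (2R,3S,3aS)-3a-allyl-5,7-dimethoxy-2-methyl-4-(phenylselanyl)-3-(3,4,5-trimethoxyphenyl)-3,3a,4,5-tetrahydro-1-benzofuran-6(2H)-one F3 as a C4/C5 mixture. Bu3SnH/AIBN (PhH, 80 °C) cleaves the C–Se bond homolytically to leave CH2 at C4. The same K2CO3/MeOH equilibration then gives 15.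

Step 4 (one-pot DIBAL/ArMgBr). The risks are over-reduction to the primary alcohol and partial epimerisation of the α-aryloxy aldehyde. The fallback sets out from ester 6 and returns at carbinol 9. Treatment of 6 with MeNHOMe·HCl/i-PrMgCl (THF, −20 °C) gives the Weinreb amide (2R)-2-(6-allyl-2,3,4-trimethoxyphenoxy)-N-methoxy-N-methylpropanamide F4. Grignard 7 adds once to give (2R)-2-(6-allyl-2,3,4-trimethoxyphenoxy)-1-(3,4,5-trimethoxyphenyl)propan-1-one F5. NaBH4 (MeOH, 0 °C) reduces F5 to 9; either carbinol epimer is acceptable.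

## Further compounds

F1 | step 5 | (S)-1-(3,4,5-trimethoxyphenyl)propan-2-ol | C[C@H](O)Cc1cc(OC)c(OC)c(OC)c1
F2 | step 5 | 1-allyl-3,4,5-trimethoxy-2-{[(2R)-1-(3,4,5-trimethoxyphenyl)propan-2-yl]oxy}benzene | C[C@H](Cc1cc(OC)c(OC)c(OC)c1)Oc1c(CC=C)cc(OC)c(OC)c1OC
F3 | step 6 | (2R,3S,3aS)-3a-allyl-5,7-dimethoxy-2-methyl-4-(phenylselanyl)-3-(3,4,5-trimethoxyphenyl)-3,3a,4,5-tetrahydro-1-benzofuran-6(2H)-one, C4/C5 mixture | C=CC[C@@]12C([Se]c3ccccc3)C(OC)C(=O)C(OC)=C1O[C@H](C)[C@H]2c1cc(OC)c(OC)c(OC)c1
F4 | step 4 | (2R)-2-(6-allyl-2,3,4-trimethoxyphenoxy)-N-methoxy-N-methylpropanamide | CON(C)C(=O)[C@@H](C)Oc1c(CC=C)cc(OC)c(OC)c1OC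
F5 | step 4 | (2R)-2-(6-allyl-2,3,4-trimethoxyphenoxy)-1-(3,4,5-trimethoxyphenyl)propan-1-one | C[C@@H](Oc1c(CC=C)cc(OC)c(OC)c1OC)C(=O)c1cc(OC)c(OC)c(OC)c1
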